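**Plan**

1. Retrosynthesis: the side chain is cut at C13=C14 and C13–C16 (back to a C13 aldehyde) and C8=C17 back to a C8 ketone; C6–OH and C5–H go back to a C5=C6 alkene; ring A is cut at C3–C4, giving a six-membered lactone C18(=O)–O–C1 that carries C2=C3 as a vinyl group; the lactone is cut at C4=C5 and O–C18, then C1–C10 and C9–C11, down to an α-methyl cyclohexenone ketal.
2. Forward: ring B is a commercial cyclohexanedione monoketal; one three-component step adds the C9 chain and the C1–C3 unit; a temporary lactone ring (C18, O, C1, C10, C5, C4) is closed; ring A is formed last by contraction of this lactone; then C6 is oxygenated, the side chain completed and C8 methylenated.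
3. Enabling feature: C4 of ring A carries an oxidised one-carbon substituent (C18, the benzoyloxymethyl carbon) and C1 lies 1,4 to C4 across ring A. C18 and an oxygen on C1 can therefore be tied into a lactone whose enolate carbon (C4) and vinyl terminus (C3) are the two ends of a [3,3] array; the C6 oxygen next to C5 lets the C5=C6 alkene left by the dienolate be used.
4. Stereochemistry: C9 from catalyst-controlled conjugate addition; C10 from enolate trapping anti to the C9 chain; C1 (auxiliary centre) from a chair aldol transition state; C4 from C1 by chirality transfer in the rearrangement; C5 and C6 from α-face hydroboration; 13Z from stereoretentive coupling of an E-enol phosphate.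
5. Labdane numbering (C1 to C20; β is the face of the C10 methyl group) is used for all intermediates.

Key step: step 6

**Route**

Step 1
Reactants: 1 7-methyl-1,4-dioxaspiro[4.5]decan-8-one (racemic)
Product: 2 trimethyl[(7-methyl-1,4-dioxaspiro[4.5]dec-7-en-8-yl)oxy]silane
Conditions: TMSCl, NaI, Et3N, MeCN, rt
Reagents that add atoms: chlorotrimethylsilane, C[Si](C)(C)Cl
Why: Silyl enol ether formation under equilibrating conditions (iodotrimethylsilane made in the flask) should place the double bond towards the methyl-bearing carbon, which also erases the stereocentre of racemic 1.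

Step 2
Reactants: 2 trimethyl[(7-methyl-1,4-dioxaspiro[4.5]dec-7-en-8-yl)oxy]silane
Product: 3 7-methyl-1,4-dioxaspiro[4.5]dec-6-en-8-one
Conditions: Pd(OAc)2 (10 mol %), O2 (1 atm), DMSO, 50 °C
Reagents that add atoms: none
Why: Saegusa–Ito dehydrogenation (palladation at the methyl-bearing carbon, β-hydride elimination towards the ring CH2) should give the α-methyl enone; the minor regioisomer from step 1 gives a separable enone.

Step 3
Reactants: 3 7-methyl-1,4-dioxaspiro[4.5]dec-6-en-8-one; 4 [2-(1,3-dioxan-2-yl)ethyl]magnesium bromide; 5 acrolein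
Product: 7 (6R,7S)-6-[2-(1,3-dioxan-2-yl)ethyl]-7-[(1S)-1-hydroxyprop-2-en-1-yl]-7-methyl-1,4-dioxaspiro[4.5]decan-8-one, via magnesium enolate 6 (not isolated)
Conditions: Cu(OTf)2 (3 mol %), chiral hydroxyalkyl imidazolinium salt (carbene ligand precursor, 4 mol %, antipode that gives 6R), Et2O, −30 °C; then 5, −78 °C; aq. NH4Cl
Reagents that add atoms: none
Why: Copper-catalysed asymmetric conjugate addition of the Grignard reagent sets C9 under ligand control, and the magnesium enolate then adds to acrolein (tandem conjugate addition–aldol) anti to the new C9 chain (C10, methyl cis to the chain) through a Zimmerman–Traxler chair with the vinyl group equatorial (C1 carbinol).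

Step 4
Reactants: 7 hydroxy ketone; 8 2-(diethoxyphosphoryl)propanoic acid
Product: 9 (1S)-1-[(6R,7S)-6-[2-(1,3-dioxan-2-yl)ethyl]-7-methyl-8-oxo-1,4-dioxaspiro[4.5]decan-7-yl]prop-2-en-1-yl 2-(diethoxyphosphoryl)propanoate
Conditions: DCC, DMAP, CH2Cl2, 0 °C to rt
Reagents that add atoms: none
Why: Steglich esterification acylates the hindered allylic alcohol under near-neutral conditions, which should avoid retro-aldol cleavage; the phosphonate carbon is a mixture of no consequence.

Step 5
Reactants: 9 phosphonate ester
Product: 10 bicyclic α-methyl-α,β-unsaturated δ-lactone (lactone ring C18(=O)–O–C1–C10–C5=C4; (1S)-1-vinyl; 10-methyl; C8 ethylene ketal; C9 2-(1,3-dioxan-2-yl)ethyl chain)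
Conditions: NaH, THF, 0 °C to 65 °C
Reagents that add atoms: none
Why: Intramolecular Horner–Wadsworth–Emmons olefination of the C5 ketone should close the six-membered lactone, whose ring fixes the alkene geometry (C18 cis to C10).

Step 6
Reactants: 10 unsaturated vinyl lactone
Product: 13 ring A diene acid (C1=C2 and C5=C6; 4α-CO2H; 4β-CH3; 10β-CH3; C8 ethylene ketal; 9β chain), via silyl ketene acetal 11 (not isolated), via silyl ester 12 (not isolated)
Conditions: LDA, TMSCl/Et3N, THF, −78 °C; then toluene, 105 °C; then H2O/THF, rt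
Reagents that add atoms: none
Why: γ-Deprotonation of the unsaturated lactone at C6 and O-silylation give the cyclic silyl ketene acetal 11, whose C4=C18–O–C1–C2=C3 array undergoes a thermal [3,3]-sigmatropic shift that forms C3–C4 and breaks O–C1, so that the carboxyl carbon C18 is extruded from the ring and stays on C4. The closest known reaction type is the Ireland–Claisen ring contraction of alkenyl lactone silyl ketene acetals to cycloalkene carboxylic acids, run here on a dienolate. Ring A closes through the boat-like transition state that an endocyclic ketene acetal enforces (C1 and C4 as the bridgeheads of a bicyclo[2.2.2]octane-like array); because C5 is trigonal, ring B adds no trans-fusion strain. The new quaternary centre C4 is set by suprafacial chirality transfer from the C1 carbinol: the vinyl group lies on the lactone face syn to the C10 methyl, C3 is delivered to that face, and C18 ends up α with the methyl β. The step needs O- over C-silylation and bonding at the α-carbon of the dienolate; the cold internal TMSCl/Et3N quench should favour the former, and only C4 can reach C3 in a six-membered array.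

Step 7
Reactants: 13 ring A diene acid
Product: 14 primary alcohol (4α-CH2OH; otherwise as 13)
Conditions: LiAlH4, THF, 0 °C to 65 °C; aq. NaOH work-up
Reagents that add atoms: none
Why: Hydride reduction of the neopentyl carboxylic acid should give the C18 alcohol while alkenes, ketal and acetal stay untouched.

Step 8
Reactants: 14 primary alcohol
Product: 15 C18 benzoate
Conditions: BzCl, pyridine, DMAP (cat.), CH2Cl2, 0 °C to rt
Reagents that add atoms: benzoyl chloride, O=C(Cl)c1ccccc1
Why: Standard acylation of the only hydroxyl group installs the benzoate of the target.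

Step 9
Reactants: 15 C18 benzoate
Product: 16 1,2-dihydro benzoate (ring A saturated; C5=C6 kept)
Conditions: H2 (1 atm), RhCl(PPh3)3 (5 mol %), benzene/EtOH, rt
Reagents that add atoms: none
Why: Homogeneous hydrogenation with RhCl(PPh3)3 should reduce the cis-disubstituted C1=C2 alkene and leave the trisubstituted C5=C6 alkene, which is flanked by two quaternary carbons.

Step 10
Reactants: 16 1,2-dihydro benzoate
Product: 18 6α-alcohol (5α-H; 4α-CH2OBz; C8 ketal; C13 acetal), via 6α-borane 17 (not isolated)
Conditions: BH3·THF, THF, 0 °C to rt; then 30 % H2O2, aq. NaOAc, 0 °C to rt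
Reagents that add atoms: hydrogen peroxide, OO
Why: Hydroboration–oxidation should add H to C5 and boron to C6 syn from the α face, opposite to the axial β-methyl groups on C4 and C10, which sets the trans ring fusion and the 6α-hydroxyl; buffered oxidation spares the benzoate.

Step 11
Reactants: 18 6α-alcohol
Product: 19 18-benzoyloxy-6α-hydroxy-8-oxo-14,15,16,17-tetranorlabdan-13-al
Conditions: 1 M HCl, THF, rt
Reagents that add atoms: water, O
Why: Mild acid hydrolysis should remove the dioxolane ketal and the dioxane acetal together, while the benzoate survives.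

Step 12
Reactants: 19 keto aldehyde; 20 tert-butyl diazoacetate
Product: 21 tert-butyl 18-benzoyloxy-6α-hydroxy-8,13-dioxo-16,17-dinorlabdan-15-oate
Conditions: SnCl2 (10 mol %), CH2Cl2, rt
Reagents that add atoms: none
Why: The Roskamp homologation converts an aldehyde into a β-keto ester with loss of N2 and should leave the hindered C8 ketone and the free hydroxyl alone.

Step 13
Reactants: 21 β-keto ester
Product: 22 (13E)-enol diethyl phosphate of 21
Conditions: ClP(O)(OEt)2 (1.05 equiv), Et3N, DMAP (cat.), HMPA, 0 °C to rt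
Reagents that add atoms: diethyl chlorophosphate, CCOP(=O)(Cl)OCC
Why: O-Phosphorylation of the β-keto ester under non-chelating conditions (amine base in HMPA) should give the E-enol phosphate, and the far more acidic keto ester reacts before the hindered C6 hydroxyl.

Step 14
Reactants: 22 E-enol phosphate
Product: 23 tert-butyl (13Z)-18-benzoyloxy-6α-hydroxy-8-oxo-17-norlabd-13-en-15-oate
Conditions: Me2CuLi (3 equiv, from MeLi and CuI), Et2O, −78 to −45 °C
Reagents that add atoms: lithium dimethylcuprate, [Li+].C[Cu-]C
Why: Cuprate substitution of the enol phosphate (addition–elimination with retention) should put the methyl group trans to the ester and so give the 13Z enoate; esters and the hindered ketone do not react at this temperature.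

Step 15
Reactants: 23 Z-enoate ketone
Product: 24 tert-butyl (13Z)-18-benzoyloxy-6α-hydroxylabda-8(17),13-dien-15-oate
Conditions: Zn, CH2Br2, TiCl4, THF/CH2Cl2, 0 °C to rt
Reagents that add atoms: dibromomethane, BrCBr
Why: Takai–Lombardo methylenation is non-basic and selective for ketones over esters, so it should convert the C8 ketone without epimerising C9 or eliminating the β-hydroxyl.

Step 16
Reactants: 24 tert-butyl ester
Product: 26 (13Z)-18-benzoyloxy-6α-hydroxylabda-8(17),13-dien-15-oic acid, via bis-silyl derivative 25 (not isolated)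
Conditions: TMSOTf, 2,6-lutidine, CH2Cl2, 0 °C; then aq. citric acid, THF/MeOH, rt
Reagents that add atoms: none
Why: Silyl triflate-mediated cleavage of the tert-butyl ester (silyl ester, loss of isobutene) followed by mild aqueous desilylation should free the acid and the C6 hydroxyl without touching the benzoate, the exocyclic alkene or the Z-enoate.

**Compound list**

1 | 7-methyl-1,4-dioxaspiro[4.5]decan-8-one (racemic) | CC1CC2(OCCO2)CCC1=O | starting material
2 | trimethyl[(7-methyl-1,4-dioxaspiro[4.5]dec-7-en-8-yl)oxy]silane | CC1=C(O[Si](C)(C)C)CCC2(OCCO2)C1 | intermediate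
3 | 7-methyl-1,4-dioxaspiro[4.5]dec-6-en-8-one | CC1=CC2(OCCO2)CCC1=O | intermediate
4 | [2-(1,3-dioxan-2-yl)ethyl]magnesium bromide | Br[Mg]CCC1OCCCO1 | starting material
5 | acrolein | C=CC=O | starting material
6 | bromomagnesium enolate of (6R)-6-[2-(1,3-dioxan-2-yl)ethyl]-7-methyl-1,4-dioxaspiro[4.5]decan-8-one | Br[Mg]OC1=C(C)[C@@H](CCC2OCCCO2)C3(OCCO3)CC1 | intermediate (not isolated)
7 | (6R,7S)-6-[2-(1,3-dioxan-2-yl)ethyl]-7-[(1S)-1-hydroxyprop-2-en-1-yl]-7-methyl-1,4-dioxaspiro[4.5]decan-8-one | O[C@@H](C=C)[C@@]1(C)C(=O)CCC2(OCCO2)[C@@H]1CCC3OCCCO3 | intermediate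
8 | 2-(diethoxyphosphoryl)propanoic acid | CCOP(=O)(OCC)C(C)C(=O)O | starting material
9 | 2-(diethoxyphosphoryl)propanoate of 7 at the allylic hydroxyl | CCOP(=O)(OCC)C(C)C(=O)O[C@@H](C=C)[C@@]1(C)C(=O)CCC2(OCCO2)[C@@H]1CCC3OCCCO3 | intermediate
10 | bicyclic α-methyl-α,β-unsaturated δ-lactone (C18(=O)–O–C1 lactone, C4=C5, 1-vinyl, C8 ethylene ketal, C9 dioxanylethyl chain) | O1CCOC12CCC3=C(C)C(=O)O[C@@H](C=C)[C@]3(C)[C@H]2CCC4OCCCO4 | intermediate
11 | cyclic trimethylsilyl ketene acetal of 10 (C4=C18 and C5=C6) | O1CCOC12CC=C3C(C)=C(O[Si](C)(C)C)O[C@@H](C=C)[C@]3(C)[C@H]2CCC4OCCCO4 | intermediate (not isolated)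
12 | trimethylsilyl ester of 13 | O1CCOC12CC=C3[C@](C)(C(=O)O[Si](C)(C)C)CC=C[C@]3(C)[C@H]2CCC4OCCCO4 | intermediate (not isolated)
13 | ring A diene acid (C1=C2, C5=C6, 4α-CO2H, 4β-CH3, 10β-CH3, C8 ketal, 9β chain) | O1CCOC12CC=C3[C@](C)(C(=O)O)CC=C[C@]3(C)[C@H]2CCC4OCCCO4 | intermediate
14 | 4α-hydroxymethyl diene | O1CCOC12CC=C3[C@](C)(CO)CC=C[C@]3(C)[C@H]2CCC4OCCCO4 | intermediate
15 | 4α-benzoyloxymethyl diene | O1CCOC12CC=C3[C@](C)(COC(=O)c4ccccc4)CC=C[C@]3(C)[C@H]2CCC5OCCCO5 | intermediate
16 | 4α-benzoyloxymethyl 5-ene (ring A saturated) | O1CCOC12CC=C3[C@](C)(COC(=O)c4ccccc4)CCC[C@]3(C)[C@H]2CCC5OCCCO5 | intermediate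
17 | 6α-boryl-5α-H intermediate | O1CCOC12C[C@H](B)[C@H]3[C@](C)(COC(=O)c4ccccc4)CCC[C@]3(C)[C@H]2CCC5OCCCO5 | intermediate (not isolated)
18 | 6α-alcohol (5α-H, 4α-CH2OBz, C8 ketal, C13 acetal) | O1CCOC12C[C@H](O)[C@H]3[C@](C)(COC(=O)c4ccccc4)CCC[C@]3(C)[C@H]2CCC5OCCCO5 | intermediate
19 | 18-benzoyloxy-6α-hydroxy-8-oxo-14,15,16,17-tetranorlabdan-13-al | O=C1C[C@H](O)[C@H]2[C@](C)(COC(=O)c3ccccc3)CCC[C@]2(C)[C@H]1CCC=O | intermediate
20 | tert-butyl diazoacetate | [N-]=[N+]=CC(=O)OC(C)(C)C | starting material
21 | tert-butyl 18-benzoyloxy-6α-hydroxy-8,13-dioxo-16,17-dinorlabdan-15-oate | O=C1C[C@H](O)[C@H]2[C@](C)(COC(=O)c3ccccc3)CCC[C@]2(C)[C@H]1CCC(=O)CC(=O)OC(C)(C)C | intermediate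
22 | (13E)-enol diethyl phosphate of 21 | O=C1C[C@H](O)[C@H]2[C@](C)(COC(=O)c3ccccc3)CCC[C@]2(C)[C@H]1CC/C(OP(=O)(OCC)OCC)=C\C(=O)OC(C)(C)C | intermediate
23 | tert-butyl (13Z)-18-benzoyloxy-6α-hydroxy-8-oxo-17-norlabd-13-en-15-oate | O=C1C[C@H](O)[C@H]2[C@](C)(COC(=O)c3ccccc3)CCC[C@]2(C)[C@H]1CC/C(C)=C\C(=O)OC(C)(C)C | intermediate
24 | tert-butyl (13Z)-18-benzoyloxy-6α-hydroxylabda-8(17),13-dien-15-oate | C=C1C[C@H](O)[C@H]2[C@](C)(COC(=O)c3ccccc3)CCC[C@]2(C)[C@H]1CC/C(C)=C\C(=O)OC(C)(C)C | intermediate
25 | 6-O-trimethylsilyl ether trimethylsilyl ester of 26 | C=C1C[C@H](O[Si](C)(C)C)[C@H]2[C@](C)(COC(=O)c3ccccc3)CCC[C@]2(C)[C@H]1CC/C(C)=C\C(=O)O[Si](C)(C)C | intermediate (not isolated)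
26 | (13Z)-18-benzoyloxy-6α-hydroxylabda-8(17),13-dien-15-oic acid | C=C1C[C@H](O)[C@H]2[C@](C)(COC(=O)c3ccccc3)CCC[C@]2(C)[C@H]1CC/C(C)=C\C(=O)O | target

**Summary**

Total step count: 16. Longest linear sequence: 16 steps (from 1).

Steps most likely to fail:

Step 6. The boat-shaped transition state may not be reached before the silyl dienol ether decomposes, or silylation may occur on carbon. The fallback sets out from 10 and comes back at 14. The lactone is opened with pyrrolidine/AlMe3 to the hydroxy amide F1, and the C1 hydroxyl is converted with ClCO2Me/pyridine into the allylic methyl carbonate F2. γ-Deprotonation with LDA gives the lithium dienolate F3, and Pd(PPh3)4 then ionises the carbonate so that C4 attacks the allyl terminus C3 in an intramolecular Tsuji–Trost alkylation to give the bicyclic amide F4. The attacked face is fixed by the tether from C10, and allylic strain should place the amide carbon syn to C6–H, which leads to the same C4 configuration. Reduction of F4 with LiEt3BH gives 14.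

Step 3. Facial selectivity at the aldehyde carbon in the aldol trapping may be low, so that the C1 epimer forms beside 7 and C4 would later be set wrongly. The fallback sets out from 3 and comes back at 7. The conjugate addition and acrolein trapping are run as described; the mixture of 7 and the C1 epimer F5 is oxidised with Dess–Martin periodinane to the vinyl ketone F6. The enone carbonyl is then reduced under reagent control (CBS oxazaborolidine, catecholborane, −78 °C, the catalyst antipode that gives the 1S carbinol) to return 7.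

Step 5. The phosphonate anion may fail to add to the hindered ketone next to the quaternary C10, with ester cleavage taking over. The fallback sets out from 7 and comes back at 10. Alcohol 7 is acylated with 2-bromopropanoyl bromide/pyridine to the α-bromo ester F7; SmI2 (THF, −78 °C) brings about an intramolecular Reformatsky addition to the C5 ketone and gives the β-hydroxy lactone F8. Dehydration (SOCl2, pyridine, then DBU to move the alkene into conjugation) gives 10.

**Further compounds**

F1 | step 6 | hydroxy pyrrolidine amide from opening of 10 | O=C(N1CCCC1)/C(C)=C2/CCC3(OCCO3)[C@H](CCC4OCCCO4)[C@@]2(C)[C@@H](O)C=C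
F2 | step 6 | allylic methyl carbonate of F1 | O=C(N1CCCC1)/C(C)=C2/CCC3(OCCO3)[C@H](CCC4OCCCO4)[C@@]2(C)[C@@H](OC(=O)OC)C=C
F3 | step 6 | lithium dienolate of F2 | [Li]OC(N1CCCC1)=C(C)C2=CCC3(OCCO3)[C@H](CCC4OCCCO4)[C@@]2(C)[C@@H](OC(=O)OC)C=C
F4 | step 6 | pyrrolidine amide of 13 | O1CCOC12CC=C3[C@](C)(C(=O)N4CCCC4)CC=C[C@]3(C)[C@H]2CCC5OCCCO5
F5 | step 3 | C1 epimer of 7 | O[C@H](C=C)[C@@]1(C)C(=O)CCC2(OCCO2)[C@@H]1CCC3OCCCO3
F6 | step 3 | vinyl ketone from oxidation of 7 and F5 | C=CC(=O)[C@@]1(C)C(=O)CCC2(OCCO2)[C@@H]1CCC3OCCCO3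
F7 | step 5 | 2-bromopropanoate of 7 | CC(Br)C(=O)O[C@@H](C=C)[C@@]1(C)C(=O)CCC2(OCCO2)[C@@H]1CCC3OCCCO3
F8 | step 5 | β-hydroxy lactone (C5 hydroxyl, C4 methyl, mixture at C4 and C5) | O1CCOC12CCC3(O)C(C)C(=O)O[C@@H](C=C)[C@]3(C)[C@H]2CCC4OCCCO4
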